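**Plan**
- Retrosynthesis: the 2'-O-MOM group and the 7-O-methyl group come off first. O1–C2 of ring C is then opened to an o-hydroxyaryl ynone. Last, O1–C8a and C4–C4a are cut together, giving a ring A aryne and a ring B arylpropiolic acid.
- Enabling feature: in the fully substituted ring A, the neighbouring carbons C8a and C4a carry O1 and the C4 acyl carbon. Each is flanked by a methoxyl (C8, C5), and O6 and O7 can wear the same benzyl group, so the aryne is symmetric and poses no regiochemical question.
- Forward: ring A is built up from 2,5-dimethoxyphenol to an o-silylaryl triflate (steps 1–6) and ring B from 2-hydroxy-6-methoxybenzaldehyde to the propiolic acid (steps 7–9). The halves are joined in step 10, and ring C closes 6-endo in step 11.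
- End game: hydrogenolysis frees the 6,7-diol, the more acidic 7-OH is methylated, and the MOM group is removed.
- Stereochemistry: the target has no stereocentre and no stereogenic double bond, so nothing has to be set.

Key step: step 10

Assumption: 2,5-dimethoxyphenol, 2-hydroxy-6-methoxybenzaldehyde and benzyl bromide are purchased. Flavone numbering (O1 to C8a, primed locants for ring B) is used for ring atoms throughout.

Step 1
Reactants: 1 2,5-dimethoxyphenol
Product: 2 2-hydroxy-3,6-dimethoxybenzaldehyde
Conditions: MgCl2 (2 equiv), Et3N (4 equiv), (CH2O)n (7 equiv), MeCN, reflux; then 1 M HCl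
Reagents that add atoms: formaldehyde (as paraformaldehyde), C=O
Why: In this Casnati–Skattebøl ortho-formylation the magnesium phenoxide delivers formaldehyde to the only free ortho carbon, and a second formaldehyde oxidises the benzylic alkoxide to the aldehyde by hydride transfer.

Step 2
Reactants: 2 2-hydroxy-3,6-dimethoxybenzaldehyde
Product: 3 3,6-dimethoxybenzene-1,2-diol
Conditions: 30% H2O2, aq NaOH, THF, 0 °C to rt, N2; then 1 M HCl
Reagents that add atoms: hydrogen peroxide, OO
Why: In this Dakin oxidation hydroperoxide adds to the ortho-hydroxy aldehyde, the electron-rich aryl group migrates to oxygen and the formate is hydrolysed in the basic medium, with air excluded because the catechol oxidises easily.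

Step 3
Reactants: 3 3,6-dimethoxybenzene-1,2-diol; 4 benzyl bromide
Product: 5 2,3-bis(benzyloxy)-1,4-dimethoxybenzene
Conditions: 4 (2.4 equiv), K2CO3 (2.5 equiv), DMF, 60 °C
Reagents that add atoms: none
Why: A double Williamson etherification should give the symmetric tetraether, and benzyl is chosen because it later leaves by hydrogenolysis without touching a MOM acetal.

Step 4
Reactants: 5 2,3-bis(benzyloxy)-1,4-dimethoxybenzene
Product: 6 1,2-bis(benzyloxy)-4,5-dibromo-3,6-dimethoxybenzene
Conditions: NBS (2.2 equiv), MeCN, 0 to 40 °C, dark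
Reagents that add atoms: N-bromosuccinimide, O=C1CCC(=O)N1Br
Why: In this electrophilic aromatic bromination the two remaining ring positions are equivalent, each ortho to a methoxyl and para to a benzyloxy group and far more activated than the benzyl rings, while polar conditions in the dark avoid benzylic radical bromination.

Step 5
Reactants: 6 1,2-bis(benzyloxy)-4,5-dibromo-3,6-dimethoxybenzene
Product: 9 3,4-bis(benzyloxy)-6-bromo-2,5-dimethoxyphenol, via aryl Grignard reagent 7 (not isolated), via dimethyl arylboronate 8 (not isolated)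
Conditions: iPrMgCl·LiCl (1.1 equiv), THF, −20 °C; B(OMe)3, −20 °C to rt; 30% H2O2, aq NaOH, 0 °C; then 1 M HCl
Reagents that add atoms: hydrogen peroxide, OO
Why: In this bromine–magnesium exchange, borylation and oxidation sequence either bromine of the symmetric dibromide gives the same product, the ortho bromine and ortho methoxyl speed up a single exchange, and the o-bromoarylmagnesium species does not eliminate at this temperature.

Step 6
Reactants: 9 3,4-bis(benzyloxy)-6-bromo-2,5-dimethoxyphenol
Product: 12 4,5-bis(benzyloxy)-3,6-dimethoxy-2-(trimethylsilyl)phenyl trifluoromethanesulfonate, via trimethylsilyl ether 10 (not isolated), via lithium silylphenoxide 11 (not isolated)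
Conditions: HMDS, THF, 70 °C, evaporate; n-BuLi (1.1 equiv), THF, −78 °C; Tf2O (1.2 equiv), −78 to 0 °C
Reagents that add atoms: hexamethyldisilazane, C[Si](C)(C)N[Si](C)(C)C; trifluoromethanesulfonic anhydride, O=S(=O)(OS(=O)(=O)C(F)(F)F)C(F)(F)F
Why: After O-silylation, bromine–lithium exchange (faster at −78 °C than benzylic deprotonation) triggers a retro-Brook 1,3-shift of silicon from O to C, and the resulting phenoxide is triflated in the same flask, which is the standard route to o-silylaryl triflates.

Step 7
Reactants: 13 2-hydroxy-6-methoxybenzaldehyde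
Product: 14 2-methoxy-6-(methoxymethoxy)benzaldehyde
Conditions: MOMCl (1.5 equiv), iPr2NEt (2 equiv), CH2Cl2, 0 °C to rt
Reagents that add atoms: chloromethyl methyl ether, COCCl
Why: O-Alkylation of the phenol gives a MOM acetal, a group that tolerates organolithiums, fluoride, amines, hydrogenolysis and carbonate base and leaves only under acid.

Step 8
Reactants: 14 2-methoxy-6-(methoxymethoxy)benzaldehyde
Product: 15 2-(2,2-dibromoethenyl)-1-methoxy-3-(methoxymethoxy)benzene
Conditions: CBr4 (2 equiv), PPh3 (4 equiv), Et3N (1 equiv), CH2Cl2, 0 °C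
Reagents that add atoms: tetrabromomethane, BrC(Br)(Br)Br
Why: In the first stage of the Corey–Fuchs sequence the dibromomethylene ylide olefinates the aldehyde in Wittig fashion, and the amine buffers the medium for the sake of the acetal.

Step 9
Reactants: 15 2-(2,2-dibromoethenyl)-1-methoxy-3-(methoxymethoxy)benzene
Product: 17 3-[2-methoxy-6-(methoxymethoxy)phenyl]prop-2-ynoic acid, via lithium acetylide 16 (not isolated)
Conditions: n-BuLi (2.2 equiv), THF, −78 to −20 °C; CO2 (dry gas), −78 °C to rt; 1 M HCl to pH 3, 0 °C
Reagents that add atoms: carbon dioxide, O=C=O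
Why: In the second stage of the Corey–Fuchs sequence, bromine–lithium exchange and a Fritsch–Buttenberg–Wiechell-type 1,2-shift give the alkyne, the second equivalent of base turns it into the acetylide, carboxylation follows, and the brief cold acidification spares the MOM group.

Step 10
Reactants: 12 4,5-bis(benzyloxy)-3,6-dimethoxy-2-(trimethylsilyl)phenyl trifluoromethanesulfonate; 17 3-[2-methoxy-6-(methoxymethoxy)phenyl]prop-2-ynoic acid
Product: 20 1-[3,4-bis(benzyloxy)-6-hydroxy-2,5-dimethoxyphenyl]-3-[2-methoxy-6-(methoxymethoxy)phenyl]prop-2-yn-1-one, via caesium propiolate 18 (not isolated), via tetraalkoxybenzyne 19 (not isolated)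
Conditions: 17 (1.5 equiv), Cs2CO3 (0.75 equiv), MeOH, 0 °C, evaporate, PhMe azeotrope; 12 (1 equiv), CsF (4 equiv), THF (0.02 M), sealed tube, 100 °C; AcOH, 0 °C
Reagents that add atoms: none
Why: Fluoride attacks the silicon of 12 and triflate departs to release aryne 19; a carboxylate oxygen of 18 adds to one aryne carbon (O1–C8a), and the carbanion left on the neighbouring carbon attacks its own ester carbonyl through a four-membered alkoxide whose opening moves the acyl group from oxygen to carbon (C4–C4a), leaving the caesium phenoxide of 20. The closest known reaction type is the fluoride-induced insertion of arynes into the C–O bond of carboxylic acids, arylpropiolic acids included, which gives o-hydroxyaryl ketones. No ring closes and no stereocentre forms, because attack of the phenoxide on the alkyne would place a carbanion at C3 that needs a proton, and the aprotic medium withholds one until the cold AcOH quench, after which the phenol is hydrogen-bonded to the ketone. Regioselectivity is not an issue, since the two aryne carbons of 19 are equivalent, each being flanked by a methoxyl and then a benzyloxy group. The step needs acyl shift to win over protonation (which would stop at the aryl ester) and over attack on the distal alkyne carbon; the first is secured by the preformed, dried salt in THF, and the second by the preferred ester conformation, which holds the alkyne away from the carbanion. The excess of 18 and the slow release of 19 by sparingly soluble CsF should keep the hindered product phenoxide from being arylated.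

Step 11
Reactants: 20 1-[3,4-bis(benzyloxy)-6-hydroxy-2,5-dimethoxyphenyl]-3-[2-methoxy-6-(methoxymethoxy)phenyl]prop-2-yn-1-one
Product: 22 6,7-bis(benzyloxy)-5,8-dimethoxy-2-[2-methoxy-6-(methoxymethoxy)phenyl]-4H-chromen-4-one, via diethylamino enone 21 (not isolated)
Conditions: Et2NH (5 equiv), EtOH, reflux
Reagents that add atoms: none
Why: Aza-Michael addition of the amine at the alkyne carbon that bears ring B gives enaminone 21, and the phenol then displaces the amine at that same carbon by addition–elimination, so ring C should close only in the 6-endo sense (flavone) and not 5-exo (aurone).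

Step 12
Reactants: 22 6,7-bis(benzyloxy)-5,8-dimethoxy-2-[2-methoxy-6-(methoxymethoxy)phenyl]-4H-chromen-4-one
Product: 23 6,7-dihydroxy-5,8-dimethoxy-2-[2-methoxy-6-(methoxymethoxy)phenyl]-4H-chromen-4-one
Conditions: H2 (1 atm), 10% Pd/C, EtOAc/MeOH, rt; filtered and concentrated under Ar
Reagents that add atoms: none
Why: Catalytic hydrogenolysis cleaves both aryl benzyl ethers, while the MOM acetal, the methyl ethers and the conjugated C2–C3 bond of the chromone are inert at ambient pressure and temperature, and the oxidisable catechol is carried on at once.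

Step 13
Reactants: 23 6,7-dihydroxy-5,8-dimethoxy-2-[2-methoxy-6-(methoxymethoxy)phenyl]-4H-chromen-4-one
Product: 24 6-hydroxy-5,7,8-trimethoxy-2-[2-methoxy-6-(methoxymethoxy)phenyl]-4H-chromen-4-one
Conditions: MeI (1.0 equiv), K2CO3 (1.0 equiv), DMF, 0 °C to rt, Ar
Reagents that add atoms: iodomethane, CI
Why: In this site-selective Williamson methylation the 7-OH lies para to C4a and is conjugated with the C4 carbonyl like a vinylogous acid, so one equivalent of base should form mainly the 7-phenoxide, which takes up the single equivalent of MeI, as is usual for 6,7-dihydroxy- and 5,6,7-trihydroxyflavones.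

Step 14
Reactants: 24 6-hydroxy-5,7,8-trimethoxy-2-[2-methoxy-6-(methoxymethoxy)phenyl]-4H-chromen-4-one
Product: 25 6,2'-dihydroxy-5,7,8,6'-tetramethoxyflavone
Conditions: 3 M HCl (cat.), MeOH, 40 °C
Reagents that add atoms: none
Why: Acid-catalysed transacetalisation with methanol removes the MOM group under conditions too mild to cleave aryl methyl ethers or to open the pyrone ring.

**Compound list**
1 | 2,5-dimethoxyphenol | COc1ccc(OC)c(O)c1 | starting material
2 | 2-hydroxy-3,6-dimethoxybenzaldehyde | COc1ccc(OC)c(C=O)c1O | intermediate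
3 | 3,6-dimethoxybenzene-1,2-diol | COc1ccc(OC)c(O)c1O | intermediate
4 | benzyl bromide | BrCc1ccccc1 | starting material
5 | 2,3-bis(benzyloxy)-1,4-dimethoxybenzene | COc1ccc(OC)c(OCc2ccccc2)c1OCc1ccccc1 | intermediate
6 | 1,2-bis(benzyloxy)-4,5-dibromo-3,6-dimethoxybenzene | COc1c(Br)c(Br)c(OC)c(OCc2ccccc2)c1OCc1ccccc1 | intermediate
7 | [3,4-bis(benzyloxy)-6-bromo-2,5-dimethoxyphenyl]magnesium chloride | COc1c(Br)c([Mg]Cl)c(OC)c(OCc2ccccc2)c1OCc1ccccc1 | intermediate
8 | dimethyl [3,4-bis(benzyloxy)-6-bromo-2,5-dimethoxyphenyl]boronate | COc1c(Br)c(B(OC)OC)c(OC)c(OCc2ccccc2)c1OCc1ccccc1 | intermediate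
9 | 3,4-bis(benzyloxy)-6-bromo-2,5-dimethoxyphenol | COc1c(Br)c(O)c(OC)c(OCc2ccccc2)c1OCc1ccccc1 | intermediate
10 | [3,4-bis(benzyloxy)-6-bromo-2,5-dimethoxyphenoxy]trimethylsilane | COc1c(Br)c(O[Si](C)(C)C)c(OC)c(OCc2ccccc2)c1OCc1ccccc1 | intermediate
11 | lithium 3,4-bis(benzyloxy)-2,5-dimethoxy-6-(trimethylsilyl)phenolate | COc1c([Si](C)(C)C)c([O-])c(OC)c(OCc2ccccc2)c1OCc1ccccc1.[Li+] | intermediate
12 | 4,5-bis(benzyloxy)-3,6-dimethoxy-2-(trimethylsilyl)phenyl trifluoromethanesulfonate | COc1c(OCc2ccccc2)c(OCc2ccccc2)c(OC)c(OS(=O)(=O)C(F)(F)F)c1[Si](C)(C)C | intermediate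
13 | 2-hydroxy-6-methoxybenzaldehyde | COc1cccc(O)c1C=O | starting material
14 | 2-methoxy-6-(methoxymethoxy)benzaldehyde | COCOc1cccc(OC)c1C=O | intermediate
15 | 2-(2,2-dibromoethenyl)-1-methoxy-3-(methoxymethoxy)benzene | COCOc1cccc(OC)c1C=C(Br)Br | intermediate
16 | {[2-methoxy-6-(methoxymethoxy)phenyl]ethynyl}lithium | COCOc1cccc(OC)c1C#C[Li] | intermediate
17 | 3-[2-methoxy-6-(methoxymethoxy)phenyl]prop-2-ynoic acid | COCOc1cccc(OC)c1C#CC(=O)O | intermediate
18 | caesium 3-[2-methoxy-6-(methoxymethoxy)phenyl]prop-2-ynoate | COCOc1cccc(OC)c1C#CC(=O)[O-].[Cs+] | intermediate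
19 | 4,5-bis(benzyloxy)-3,6-dimethoxybenzyne (1,2-didehydrobenzene) | COC1=C(OCc2ccccc2)C(OCc2ccccc2)=C(OC)C#C1 | intermediate
20 | 1-[3,4-bis(benzyloxy)-6-hydroxy-2,5-dimethoxyphenyl]-3-[2-methoxy-6-(methoxymethoxy)phenyl]prop-2-yn-1-one | COCOc1cccc(OC)c1C#CC(=O)c1c(O)c(OC)c(OCc2ccccc2)c(OCc2ccccc2)c1OC | intermediate
21 | (E)-1-[3,4-bis(benzyloxy)-6-hydroxy-2,5-dimethoxyphenyl]-3-(diethylamino)-3-[2-methoxy-6-(methoxymethoxy)phenyl]prop-2-en-1-one (alkene geometry of no consequence) | CCN(CC)/C(c1c(OC)cccc1OCOC)=C/C(=O)c1c(O)c(OC)c(OCc2ccccc2)c(OCc2ccccc2)c1OC | intermediate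
22 | 6,7-bis(benzyloxy)-5,8-dimethoxy-2-[2-methoxy-6-(methoxymethoxy)phenyl]-4H-chromen-4-one | COCOc1cccc(OC)c1-c1cc(=O)c2c(OC)c(OCc3ccccc3)c(OCc3ccccc3)c(OC)c2o1 | intermediate
23 | 6,7-dihydroxy-5,8-dimethoxy-2-[2-methoxy-6-(methoxymethoxy)phenyl]-4H-chromen-4-one | COCOc1cccc(OC)c1-c1cc(=O)c2c(OC)c(O)c(O)c(OC)c2o1 | intermediate
24 | 6-hydroxy-5,7,8-trimethoxy-2-[2-methoxy-6-(methoxymethoxy)phenyl]-4H-chromen-4-one | COCOc1cccc(OC)c1-c1cc(=O)c2c(OC)c(O)c(OC)c(OC)c2o1 | intermediate
25 | 6,2'-dihydroxy-5,7,8,6'-tetramethoxyflavone, i.e. 6-hydroxy-2-(2-hydroxy-6-methoxyphenyl)-5,7,8-trimethoxy-4H-chromen-4-one | COc1cccc(O)c1-c1cc(=O)c2c(OC)c(O)c(OC)c(OC)c2o1 | target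

**Step count**
- Total step count: 14.
- Longest linear sequence: 11 steps (steps 1–6 and 10–14). The three-step branch to acid 17 joins at step 10.

**Steps most likely to fail**

Step 10. The aryl anion may pick up a stray proton before the acyl group has moved, so that the reaction stops at O-arylation. The propiolate salt may lose CO2 on heating, and the phenoxide may close onto the alkyne early and without control of ring size. The fallback sets out from bromophenol 9 and acid 17 and first makes the O1–C8a connection as an ordinary ester. EDC·HCl and DMAP in CH2Cl2 should give 3,4-bis(benzyloxy)-6-bromo-2,5-dimethoxyphenyl 3-[2-methoxy-6-(methoxymethoxy)phenyl]prop-2-ynoate F1. Bromine–lithium exchange with t-BuLi (2 equiv) in THF/Et2O at −100 °C then produces the same o-acyloxyaryl anion, but cold and free of proton donors. An anionic Fries-type 1,3-shift of the acyl group from O to C, followed by an AcOH quench, should lead to ynone 20, where the route is rejoined.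

Step 13. The two neighbouring hydroxyls may be poorly distinguished, methylation may run on to the diether, and the electron-rich catechol may be oxidised by air under base. The fallback sets out from diol 23 and turns the acidity difference into a leaving-group difference.
- Ac2O in pyridine should give 5,8-dimethoxy-2-[2-methoxy-6-(methoxymethoxy)phenyl]-4-oxo-4H-chromene-6,7-diyl diacetate F2.
- PhSH and imidazole in NMP at 0 °C should remove only the acetate on the better leaving 7-phenoxide, giving 7-hydroxy-5,8-dimethoxy-2-[2-methoxy-6-(methoxymethoxy)phenyl]-4-oxo-4H-chromen-6-yl acetate F3.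
- A Mitsunobu methylation (MeOH, PPh3, DIAD, THF) works without base and leaves acetyl migration little chance. It should give 5,7,8-trimethoxy-2-[2-methoxy-6-(methoxymethoxy)phenyl]-4-oxo-4H-chromen-6-yl acetate F4.
- Methanolysis with K2CO3 in MeOH comes back to the route at 24.

Step 5. The exchange may be slow or incomplete on the very electron-rich ring, the o-bromoaryl Grignard reagent may lose MgBrCl on warming, and the doubly ortho-substituted boronate may protodeboronate before it is oxidised. The fallback sets out from tetraether 5, uses no organometallic reagent, and installs oxygen first and bromine last.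
- Vilsmeier–Haack formylation (POCl3, DMF, 80 °C) should give 3,4-bis(benzyloxy)-2,5-dimethoxybenzaldehyde F5.
- Baeyer–Villiger oxidation with mCPBA in CH2Cl2 should give 3,4-bis(benzyloxy)-2,5-dimethoxyphenyl formate F6.
- K2CO3 in MeOH should free 3,4-bis(benzyloxy)-2,5-dimethoxyphenol F7.
- NBS (1 equiv, MeCN, 0 °C) brominates the single remaining ring position, ortho to the hydroxyl, and the route is rejoined at 9.

**Further compounds**
F1 | step 10 | 3,4-bis(benzyloxy)-6-bromo-2,5-dimethoxyphenyl 3-[2-methoxy-6-(methoxymethoxy)phenyl]prop-2-ynoate | COCOc1cccc(OC)c1C#CC(=O)Oc1c(Br)c(OC)c(OCc2ccccc2)c(OCc2ccccc2)c1OC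
F2 | step 13 | 5,8-dimethoxy-2-[2-methoxy-6-(methoxymethoxy)phenyl]-4-oxo-4H-chromene-6,7-diyl diacetate | COCOc1cccc(OC)c1-c1cc(=O)c2c(OC)c(OC(C)=O)c(OC(C)=O)c(OC)c2o1
F3 | step 13 | 7-hydroxy-5,8-dimethoxy-2-[2-methoxy-6-(methoxymethoxy)phenyl]-4-oxo-4H-chromen-6-yl acetate | COCOc1cccc(OC)c1-c1cc(=O)c2c(OC)c(OC(C)=O)c(O)c(OC)c2o1
F4 | step 13 | 5,7,8-trimethoxy-2-[2-methoxy-6-(methoxymethoxy)phenyl]-4-oxo-4H-chromen-6-yl acetate | COCOc1cccc(OC)c1-c1cc(=O)c2c(OC)c(OC(C)=O)c(OC)c(OC)c2o1
F5 | step 5 | 3,4-bis(benzyloxy)-2,5-dimethoxybenzaldehyde | COc1cc(C=O)c(OC)c(OCc2ccccc2)c1OCc1ccccc1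
F6 | step 5 | 3,4-bis(benzyloxy)-2,5-dimethoxyphenyl formate | COc1cc(OC=O)c(OC)c(OCc2ccccc2)c1OCc1ccccc1
F7 | step 5 | 3,4-bis(benzyloxy)-2,5-dimethoxyphenol | COc1cc(O)c(OC)c(OCc2ccccc2)c1OCc1ccccc1
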